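(The numbers in the tables were computed for an exercise; scatter was added.)

Tuesday's flask and south-east look nearly the same, with 5.6 mM of free catalyst against 5.4 mM, but Tuesday's last reading comes at 120 s and south-east is asked at 4.0 min.

| setting | Tuesday's | Thursday's | east | north | south | south-east | north-west |
|---|---|---|---|---|---|---|---|
| starting material | 2.7 M | 2.7 M | 2.7 M | 2.7 M | 2.7 M | 2.7 M | 2.7 M |
| free catalyst | 5.6 mM | 14 mM | 20 mM | 4.0 mM | 10 mM | 5.4 mM | 1.5 mM |
| remark | run made earlier | run made earlier |  |  |  |  |  |
| time |  |  | 4.0 min | 4.0 min | 4.0 min | 4.0 min | 4.0 min |

| run | time / s | product / % | starting material / % |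
|---|---|---|---|
| Tuesday's | 30.0 | 22 | 65 |
| Tuesday's | 60.0 | 42 | 41 |
| Tuesday's | 90.0 | 55 | 26 |
| Tuesday's | 120 | 62 | 17 |
| Thursday's | 30.0 | 54 | 40 |
| Thursday's | 60.0 | 86 | 5 |
| Thursday's | 90.0 | 93 | 0 |
| Thursday's | 120 | 91 | 3 |

(readings scatter by 1.5 percentage points)

* all flasks from highest to lowest amount of product, in percent of the starting material charged, at 4.0 min (east / north / south / south-east / north-west)
* the amount of product, in percent of the starting material charged of the flask you put first, at 4.0 min
* the amount of product, in percent of the starting material charged of the flask you put last, at 4.0 min



Tuesday's flask gains 22% product by its first reading and 20 percentage points more by its second, while starting material drops from 65% to 41%. So early on product forms at zero order in starting material. I carry the working rate, the turnover frequency: product formed per second per free catalyst charged.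

w = (first product reading) × c(starting material) / (time × c(free catalyst))

Tuesday: 3.54 s⁻¹. Thursday: 3.47 s⁻¹.

Tuesday's last reading holds 79.0% as product plus starting material, so I expect south-east a little below that. Tuesday misses 21.0%, Thursday 7.00%, so the loss seems to grow with the time starting material stands.

I rank by catalyst: east first, north-west last. At the working rate alone, east would need 38.2 s and Thursday's flask 54.5 s to use up the charge, so I scale the loss:

east: 95.1%

For north-west, the first round runs the working rate to 4.0 min:

ceiling = w × c(free catalyst) × t / c(starting material) = 47.1%

The second round puts Tuesday's own shortfall back in. The working rate would give Tuesday's flask 88.0% by its last reading, and that reading is 62%, a ratio of 70.5%. North-west runs longer than Tuesday's flask, so I apply that ratio to its ceiling: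

north-west: 33.2%

The forecast gives east > south > south-east > north > north-west, with 95% (92% to 98%) for east and 14% (9% to 20%) for north-west, well under my figure, and reads a “catalyst-independent side path”.

The flasks give east > south > south-east > north > north-west: east 93.5%, south-east 76.2%, north-west 34.5%.

    starting material + free catalyst → catalyst intermediate (k = 23.3 L mol⁻¹ s⁻¹)
    catalyst intermediate → free catalyst + product (k = 4.07 s⁻¹)
    2 starting material → homo dimer (k = 0.00100 L mol⁻¹ s⁻¹)
    catalyst intermediate + product → spent catalyst (k = 0.00901 L mol⁻¹ s⁻¹)

East stops short of the charge mainly because of the step to homo dimer: without that step east holds 99.4% of product instead of 93.5%, which is 91% of what is missing. For north-west the working rate gave a ceiling of 47.1% and, after the second round, 33.2%, and the flask holds 34.5%. On the flask like north-west with 0.900 mM of free catalyst, the same rounds give a ceiling of 28.3% and then 19.9%, and that flask holds 23.3%.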